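**Strategy**

Everything rests on disconnecting the bond between the exocyclic methine carbon on C5 of the furan-2,4-dione ring and the ipso carbon of the neighbouring 4-hydroxy-3-prenylphenyl ring. A Mizoroki–Heck arylation of a (3S)-5-methylidene-furan-2,4-dione with a silylated 4-iodo-2-prenylphenol makes this bond and the Z double bond in one operation. It exploits the exocyclic C5=CH2 α-acyloxy enone: C5 carries no hydrogen, so β-hydride elimination can only restore the C5=CH alkene, while the quaternary C3 cannot enolise. The methylidene dione arises from a 3-aryltetronic acid by Pd-catalysed asymmetric C3-prenylation, which sets the only stereocentre, followed by C5 methylenation.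

Key step: step 9

Remark (assumption): the sense of induction of the Trost ligand on this tetronate cannot be predicted with confidence. The (R,R)-ligand is written in step 7; if a test run shows the opposite sense, the (S,S)-ligand is used so that the (3S)-dione 12 is obtained.

Remark (chemistry): the target is (3S,5Z). Both phenols are carried as TIPS ethers because these tolerate LiHMDS, Pd(0) and bicarbonate and come off with buffered fluoride; acid would cyclise the ortho-prenylphenols to chromans.

**Route**

Step 1
Reactants: 1 4-iodophenol, 2 prenyl bromide (1-bromo-3-methylbut-2-ene)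
Product: 3 4-iodo-2-(3-methylbut-2-en-1-yl)phenol
Conditions: NaH (1.05 equiv), toluene, 0 °C → rt
Reagents that add atoms: none
Why: Ortho-selective C-alkylation of the sodium phenoxide as a tight ion pair in a non-polar solvent (phenoxide C-prenylation, SN2 at the primary carbon of 2) should place the prenyl group next to OH because the para position is blocked by iodine, the O-prenyl ether being a separable by-product.

Step 2
Reactants: 3 4-iodo-2-(3-methylbut-2-en-1-yl)phenol
Product: 4 [4-iodo-2-(3-methylbut-2-en-1-yl)phenoxy]tri(propan-2-yl)silane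
Conditions: TIPSCl, imidazole, DMF, rt
Reagents that add atoms: chlorotri(propan-2-yl)silane (TIPSCl), CC(C)[Si](Cl)(C(C)C)C(C)C
Why: Standard silylation of a phenol, giving a bulky silyl ether that should survive the later Pd and mild-base steps.

Step 3
Reactants: 5 (4-hydroxyphenyl)acetic acid, 6 methyl bromoacetate
Product: 7 2-methoxy-2-oxoethyl (4-hydroxyphenyl)acetate
Conditions: KHCO3 (1.1 equiv), DMF, rt
Reagents that add atoms: none
Why: Bicarbonate deprotonates only the carboxylic acid and not the phenol, and the carboxylate displaces bromide from 6 in an SN2 O-alkylation to give the glycolate ester needed for the Dieckmann closure.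

Step 4
Reactants: 7 2-methoxy-2-oxoethyl (4-hydroxyphenyl)acetate, 2 prenyl bromide
Product: 8 2-methoxy-2-oxoethyl [4-hydroxy-3-(3-methylbut-2-en-1-yl)phenyl]acetate
Conditions: NaH (1.0 equiv), toluene, 0 °C → rt
Reagents that add atoms: none
Why: Same ortho C-prenylation of a sodium phenoxide as in step 1; one equivalent of NaH deprotonates only the phenol (the ester α-CH2 groups are far less acidic) and the two ortho positions are equivalent.

Step 5
Reactants: 8 2-methoxy-2-oxoethyl [4-hydroxy-3-(3-methylbut-2-en-1-yl)phenyl]acetate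
Product: 9 2-methoxy-2-oxoethyl {3-(3-methylbut-2-en-1-yl)-4-[tri(propan-2-yl)silyloxy]phenyl}acetate
Conditions: TIPSCl, imidazole, DMF, rt
Reagents that add atoms: chlorotri(propan-2-yl)silane (TIPSCl), CC(C)[Si](Cl)(C(C)C)C(C)C
Why: Standard phenol silylation under conditions that leave both esters untouched.

Step 6
Reactants: 9 2-methoxy-2-oxoethyl {3-(3-methylbut-2-en-1-yl)-4-[tri(propan-2-yl)silyloxy]phenyl}acetate
Product: 10 4-hydroxy-3-{3-(3-methylbut-2-en-1-yl)-4-[tri(propan-2-yl)silyloxy]phenyl}furan-2(5H)-one (3-aryltetronic acid)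
Conditions: LiHMDS (2.2 equiv), THF, −78 → 0 °C; then 1 M HCl work-up
Reagents that add atoms: none
Why: Dieckmann condensation: the arylacetate enolate attacks the methyl ester carbonyl (5-exo-trig acyl substitution) and irreversible deprotonation of the tetronic acid formed drives the ring closure, while hindered LiHMDS at low temperature should leave the aryl TIPS ether intact.

Step 7
Reactants: 10 3-aryltetronic acid, 11 prenyl acetate (3-methylbut-2-en-1-yl acetate)
Product: 12 (3S)-3-(3-methylbut-2-en-1-yl)-3-{3-(3-methylbut-2-en-1-yl)-4-[tri(propan-2-yl)silyloxy]phenyl}furan-2,4(3H,5H)-dione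
Conditions: Pd2(dba)3·CHCl3 (2.5 mol %), (R,R)-DACH-phenyl Trost ligand (7.5 mol %), CH2Cl2, 0 °C → rt
Reagents that add atoms: none
Why: Pd-catalysed asymmetric allylic alkylation (Tsuji–Trost reaction with a Trost ligand): the soft tetronate attacks the π-prenyl–Pd complex through C3 at the unsubstituted allyl terminus (attack at the CMe2 end would join two quaternary carbons, and O-prenylated material re-ionises), the chiral ligand pocket differentiating the enantiotopic faces of the planar tetronate to set the C3 quaternary stereocentre as (S), while the only base present, acetate, is too weak to enolise C5 of the product for a second allylation.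

Step 8
Reactants: 12 (3S)-3-aryl-3-prenylfuran-2,4-dione, 13 Eschenmoser's salt (N,N-dimethylmethaniminium iodide)
Product: 16 (3S)-5-methylidene-3-(3-methylbut-2-en-1-yl)-3-{3-(3-methylbut-2-en-1-yl)-4-[tri(propan-2-yl)silyloxy]phenyl}furan-2,4(3H,5H)-dione, via Mannich base 14 (not isolated), via methiodide 15 (not isolated)
Conditions: LiHMDS (1.05 equiv), THF, −78 °C; then 13, −78 → 0 °C; then MeI, rt; then aq. NaHCO3/CH2Cl2, rt; product used directly
Reagents that add atoms: none
Why: α-Methylenation of a ketone by Mannich reaction of its lithium enolate with Eschenmoser's salt, N-methylation and E1cB loss of trimethylamine; C5 is the only enolisable position (C3 is quaternary, so its configuration is untouched) and the C5 stereocentre of the intermediates disappears in the elimination.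

Step 9
Reactants: 16 (3S)-5-methylidene dione, 4 [4-iodo-2-(3-methylbut-2-en-1-yl)phenoxy]tri(propan-2-yl)silane
Product: 17 (3S,5Z)-3-(3-methylbut-2-en-1-yl)-3-{3-(3-methylbut-2-en-1-yl)-4-[tri(propan-2-yl)silyloxy]phenyl}-5-({3-(3-methylbut-2-en-1-yl)-4-[tri(propan-2-yl)silyloxy]phenyl}methylidene)furan-2,4(3H,5H)-dione
Conditions: Pd(OAc)2 (5 mol %), nBu4NCl (1 equiv), NaHCO3 (2.5 equiv), anhydrous DMF, 60 °C
Reagents that add atoms: none
Why: Mizoroki–Heck reaction: Pd(0) inserts into the C–I bond of 4, the aryl–Pd species adds syn across the exocyclic C5=CH2 bond of 16 with the aryl group on the unsubstituted CH2 terminus (the β-carbon of the C4 enone and the less hindered end) and Pd on C5, and syn-β-hydride elimination, possible only from the new benzylic CH2 because C5 bears no hydrogen, re-forms the exocyclic double bond. The closest known reaction is the ligand-free, ammonium chloride/bicarbonate Heck arylation of 2-acyloxyacrylates and 2-acylaminoacrylates, which gives (Z)-3-aryl products; 16 is the cyclic α-acyloxy enone counterpart. No ring is closed and no stereocentre is formed; the alkene geometry is controlled by the elimination transition state that keeps the aryl group syn to the ring oxygen O1 and away from the C4 carbonyl (allylic strain), and Pd–H re-addition lets any E isomer drain to the more stable Z isomer. Chemoselectivity is needed against the three trisubstituted prenyl alkenes, which are too hindered for carbopalladation, and against the acyl enol ether lactone, which is spared by the weak, non-nucleophilic base. C3 is quaternary and non-enolisable, and the ligand-free catalyst at 60 °C gives little chance for ionisation of the C3–prenyl bond, so the (S) configuration should be retained.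

Step 10
Reactants: 17 bis-TIPS ether of the target
Product: 18 (3S,5Z)-3-[4-hydroxy-3-(3-methylbut-2-en-1-yl)phenyl]-5-{[4-hydroxy-3-(3-methylbut-2-en-1-yl)phenyl]methylidene}-3-(3-methylbut-2-en-1-yl)furan-2,4(3H,5H)-dione (CNP0567773.1)
Conditions: TBAF (2.5 equiv), AcOH (2.5 equiv), THF, 0 °C
Reagents that add atoms: none
Why: Fluoride cleaves both aryl silyl ethers (Si–F bond formation), acetic acid buffering keeps phenoxide and fluoride from opening the acyl enol ether lactone, and the absence of strong acid prevents chroman formation from the ortho-prenylphenols, so C3 and the Z alkene should be unaffected.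

**Compound list**

1 | 4-iodophenol | Oc1ccc(I)cc1 | starting material
2 | prenyl bromide (1-bromo-3-methylbut-2-ene) | CC(C)=CCBr | starting material
3 | 4-iodo-2-(3-methylbut-2-en-1-yl)phenol | CC(C)=CCc1cc(I)ccc1O | intermediate
4 | [4-iodo-2-(3-methylbut-2-en-1-yl)phenoxy]tri(propan-2-yl)silane | CC(C)=CCc1cc(I)ccc1O[Si](C(C)C)(C(C)C)C(C)C | intermediate
5 | (4-hydroxyphenyl)acetic acid | OC(=O)Cc1ccc(O)cc1 | starting material
6 | methyl bromoacetate | COC(=O)CBr | starting material
7 | 2-methoxy-2-oxoethyl (4-hydroxyphenyl)acetate | COC(=O)COC(=O)Cc1ccc(O)cc1 | intermediate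
8 | 2-methoxy-2-oxoethyl [4-hydroxy-3-(3-methylbut-2-en-1-yl)phenyl]acetate | COC(=O)COC(=O)Cc1ccc(O)c(CC=C(C)C)c1 | intermediate
9 | 2-methoxy-2-oxoethyl {3-(3-methylbut-2-en-1-yl)-4-[tri(propan-2-yl)silyloxy]phenyl}acetate | COC(=O)COC(=O)Cc1ccc(O[Si](C(C)C)(C(C)C)C(C)C)c(CC=C(C)C)c1 | intermediate
10 | 4-hydroxy-3-{3-(3-methylbut-2-en-1-yl)-4-[tri(propan-2-yl)silyloxy]phenyl}furan-2(5H)-one | OC1=C(c2ccc(O[Si](C(C)C)(C(C)C)C(C)C)c(CC=C(C)C)c2)C(=O)OC1 | intermediate
11 | prenyl acetate (3-methylbut-2-en-1-yl acetate) | CC(C)=CCOC(C)=O | starting material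
12 | (3S)-3-(3-methylbut-2-en-1-yl)-3-{3-(3-methylbut-2-en-1-yl)-4-[tri(propan-2-yl)silyloxy]phenyl}furan-2,4(3H,5H)-dione | C1OC(=O)[C@@](CC=C(C)C)(c2ccc(O[Si](C(C)C)(C(C)C)C(C)C)c(CC=C(C)C)c2)C1=O | intermediate
13 | Eschenmoser's salt (N,N-dimethylmethaniminium iodide) | C=[N+](C)C.[I-] | starting material
14 | Mannich base: (3S)-5-[(dimethylamino)methyl] derivative of 12, mixture of C5 epimers | CN(C)CC1OC(=O)[C@@](CC=C(C)C)(c2ccc(O[Si](C(C)C)(C(C)C)C(C)C)c(CC=C(C)C)c2)C1=O | intermediate
15 | methiodide: (3S)-5-[(trimethylammonio)methyl] derivative of 12, iodide salt, mixture of C5 epimers | C[N+](C)(C)CC1OC(=O)[C@@](CC=C(C)C)(c2ccc(O[Si](C(C)C)(C(C)C)C(C)C)c(CC=C(C)C)c2)C1=O.[I-] | intermediate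
16 | (3S)-5-methylidene-3-(3-methylbut-2-en-1-yl)-3-{3-(3-methylbut-2-en-1-yl)-4-[tri(propan-2-yl)silyloxy]phenyl}furan-2,4(3H,5H)-dione | C=C1OC(=O)[C@@](CC=C(C)C)(c2ccc(O[Si](C(C)C)(C(C)C)C(C)C)c(CC=C(C)C)c2)C1=O | intermediate
17 | (3S,5Z)-bis-TIPS ether of the target | CC(C)=CCc1cc(/C=C2\OC(=O)[C@@](CC=C(C)C)(c3ccc(O[Si](C(C)C)(C(C)C)C(C)C)c(CC=C(C)C)c3)C2=O)ccc1O[Si](C(C)C)(C(C)C)C(C)C | intermediate
18 | (3S,5Z)-3-[4-hydroxy-3-(3-methylbut-2-en-1-yl)phenyl]-5-{[4-hydroxy-3-(3-methylbut-2-en-1-yl)phenyl]methylidene}-3-(3-methylbut-2-en-1-yl)furan-2,4(3H,5H)-dione | CC(C)=CCc1cc(/C=C2\OC(=O)[C@@](CC=C(C)C)(c3ccc(O)c(CC=C(C)C)c3)C2=O)ccc1O | target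

**Step count and risks**

Total step count: 10. Longest linear sequence: 8 steps (steps 3 to 10); steps 1 and 2 form the second branch.

Steps most likely to fail:

1. Step 9 (key step). What may go wrong: base- or heat-induced opening or oligomerisation of the acyl enol ether 16 before insertion, incomplete Z selectivity in the β-hydride elimination, or partial loss of enantiopurity through reversible Pd(0) ionisation of the C3–prenyl bond. The fallback joins the same two carbons at the saturated level and introduces the alkene afterwards; it sets out from 4 and 16 and comes back at 17. Iodide 4 is borylated (B2pin2, PdCl2(dppf), KOAc, dioxane, 80 °C) to the aryl pinacol boronate F1. Rh(I)-catalysed conjugate arylation of 16 with F1 ([Rh(cod)OH]2, dioxane/H2O, 40 °C, no added base; Hayashi–Miyaura reaction) should give the 5-(arylmethyl) dione F2 as a mixture of C5 epimers. Enolisation and selenenylation (LiHMDS, PhSeCl, THF, −78 °C) give the 5-phenylselanyl compound F3. Oxidation (H2O2, pyridine, CH2Cl2, 0 °C) triggers selenoxide syn-elimination, which can only run towards the benzylic CH2, and should deliver 17.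

2. Step 7. What may go wrong: poor discrimination between the two faces of the flat tetronate (its lactone and ketone flanks are similar in size), or competing O-prenylation and attack at the substituted allyl terminus. The fallback replaces catalytic enantiocontrol by resolution; it sets out from 10 and 11 and comes back at 12. Prenylation with an achiral catalyst (Pd(PPh3)4, CH2Cl2, rt) gives the racemic dione F4. Preparative chromatography on a chiral stationary phase (SFC, polysaccharide phase) separates 12 from the (3R)-enantiomer F5, which is discarded.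

3. Step 8. What may go wrong: double aminomethylation at C5, or re-addition of amine and oligomerisation of the very electrophilic methylidene dione during elimination and concentration. The fallback avoids 16 altogether and forms the same aryl–methine bond by cross-coupling; it sets out from 12 and comes back at 17. C5 formylation (LiHMDS, THF, −78 °C; then 2,2,2-trifluoroethyl formate) gives the 5-(hydroxymethylidene) dione F6. Sulfonylation (TsCl, N-methylimidazole, Et3N, CH2Cl2, 0 °C) at the less hindered exocyclic oxygen gives the enol tosylate F7. Suzuki–Miyaura coupling of F7 with the aryl pinacol boronate F1, made from 4 as described under step 9 (Pd(OAc)2, SPhos, K3PO4, THF, 40 °C), should give 17. If an E/Z mixture results, it is expected to converge on the Z isomer after step 10, because the free 4-hydroxybenzylidene phenol can equilibrate through its phenoxide.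

**Further compounds**

F1 | step 9 | 4,4,5,5-tetramethyl-2-{3-(3-methylbut-2-en-1-yl)-4-[tri(propan-2-yl)silyloxy]phenyl}-1,3,2-dioxaborolane | CC(C)=CCc1cc(B2OC(C)(C)C(C)(C)O2)ccc1O[Si](C(C)C)(C(C)C)C(C)C
F2 | step 9 | (3S)-3-(3-methylbut-2-en-1-yl)-3-{3-(3-methylbut-2-en-1-yl)-4-[tri(propan-2-yl)silyloxy]phenyl}-5-({3-(3-methylbut-2-en-1-yl)-4-[tri(propan-2-yl)silyloxy]phenyl}methyl)furan-2,4(3H,5H)-dione, C5 epimers | CC(C)=CCc1cc(CC2OC(=O)[C@@](CC=C(C)C)(c3ccc(O[Si](C(C)C)(C(C)C)C(C)C)c(CC=C(C)C)c3)C2=O)ccc1O[Si](C(C)C)(C(C)C)C(C)C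
F3 | step 9 | 5-(phenylselanyl) derivative of F2, C5 epimers | CC(C)=CCc1cc(CC2([Se]c4ccccc4)OC(=O)[C@@](CC=C(C)C)(c3ccc(O[Si](C(C)C)(C(C)C)C(C)C)c(CC=C(C)C)c3)C2=O)ccc1O[Si](C(C)C)(C(C)C)C(C)C
F4 | step 7 | racemic 3-(3-methylbut-2-en-1-yl)-3-{3-(3-methylbut-2-en-1-yl)-4-[tri(propan-2-yl)silyloxy]phenyl}furan-2,4(3H,5H)-dione | C1OC(=O)C(CC=C(C)C)(c2ccc(O[Si](C(C)C)(C(C)C)C(C)C)c(CC=C(C)C)c2)C1=O
F5 | step 7 | (3R)-enantiomer of 12 | C1OC(=O)[C@](CC=C(C)C)(c2ccc(O[Si](C(C)C)(C(C)C)C(C)C)c(CC=C(C)C)c2)C1=O
F6 | step 8 | (3S)-5-(hydroxymethylidene) derivative of 12 | OC=C1OC(=O)[C@@](CC=C(C)C)(c2ccc(O[Si](C(C)C)(C(C)C)C(C)C)c(CC=C(C)C)c2)C1=O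
F7 | step 8 | (3S)-5-{[(4-methylbenzenesulfonyl)oxy]methylidene} derivative of 12 | Cc1ccc(cc1)S(=O)(=O)OC=C1OC(=O)[C@@](CC=C(C)C)(c2ccc(O[Si](C(C)C)(C(C)C)C(C)C)c(CC=C(C)C)c2)C1=O
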